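**Plan**
- Retrosynthesis: the two free 7-hydroxyls are first tied as O7–CH2–O7', and the C8(B)–C8(C) biaryl bond is then cut. Next come the two O–CH2 bonds of the formal, both C8–I bonds, the pyranone of unit B (O1–C2 and C3=C4), and the O–CH2 bond of an aryloxyacetic acid.
- Enabling feature: C8 of the central 3-aryloxycoumarin (unit B) and C8 of the terminal coumarin (unit C) each sit next to a C7 phenol oxygen. One carbon between O7 and O7' makes the hindered, four-fold ortho-oxygenated coupling a closure of a seven-membered dibenzo[d,f][1,3]dioxepine (C8–C7–O–CH2–O–C7'–C8').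
- Forward: umbelliferone (unit A) is O-alkylated, and the pyranone of unit B is built onto it by Perkin condensation. Units B and C are iodinated at C8 and joined stepwise as an unsymmetrical formal; nickel closes the dioxepine and BCl3 removes the bridge.
- Stereochemistry: there is no stereocentre, and the axis carries no descriptor and is formed racemic.

Key step: step 10

Assumption: the target SMILES gives no sense to the C8–C8' axis, so racemic material is the goal.

**Step 1**
Reactants: 1 umbelliferone (7-hydroxy-2H-chromen-2-one); 2 ethyl bromoacetate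
Product: 3 ethyl 2-[(2-oxo-2H-chromen-7-yl)oxy]acetate
Conditions: K2CO3, acetone, reflux
Reagents that add atoms: none
Why: Williamson ether synthesis, in which the acidic 7-hydroxyl is the only nucleophile and the activated primary bromide reacts under carbonate conditions that leave the lactone closed.

**Step 2**
Reactants: 3 ethyl 2-[(2-oxo-2H-chromen-7-yl)oxy]acetate
Product: 4 2-[(2-oxo-2H-chromen-7-yl)oxy]acetic acid
Conditions: LiOH (1.2 equiv), THF/H2O, 0 °C to rt; then 1 M HCl
Reagents that add atoms: LiOH, [Li+].[OH-]
Why: Saponification of the activated aryloxyacetate ester outruns attack on the lactone, and the final acidification restores any lactone that has opened.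

**Step 3**
Reactants: 4 2-[(2-oxo-2H-chromen-7-yl)oxy]acetic acid; 5 2,4-dihydroxybenzaldehyde
Product: 7 2-oxo-3-[(2-oxo-2H-chromen-7-yl)oxy]-2H-chromen-7-yl acetate (A–B ether acetate), via formylaryl ester 6 (not isolated)
Conditions: Ac2O, Et3N, 120 °C
Reagents that add atoms: acetic anhydride, CC(=O)OC(C)=O
Why: Perkin (Perkin–Oglialoro) coumarin synthesis, in which acid 4 is transferred onto the 2-hydroxyl of 5 to give ester 6, whose activated OCH2 group condenses with the ortho aldehyde and loses water to close the pyranone of unit B with the aryloxy group at C3, while the 4-hydroxyl ends as its acetate.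

**Step 4**
Reactants: 7 A–B ether acetate
Product: 8 7-hydroxy-3-[(2-oxo-2H-chromen-7-yl)oxy]-2H-chromen-2-one (A–B ether)
Conditions: conc. HCl (cat.), MeOH/THF, reflux
Reagents that add atoms: none
Why: Acid-catalysed transesterification removes the aryl acetate, as is routine for Perkin-derived acetoxycoumarins, and both lactones and the aryl vinyl ether tolerate methanolic acid.

**Step 5**
Reactants: 8 A–B ether
Product: 9 7-hydroxy-8-iodo-3-[(2-oxo-2H-chromen-7-yl)oxy]-2H-chromen-2-one
Conditions: I2 (1.0 equiv), KI, 25% aq. NH3/dioxane, 0 °C to rt; then dil. HCl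
Reagents that add atoms: iodine, II
Why: Electrophilic aromatic iodination of the phenolate, which in 7-hydroxycoumarins goes to C8 (between the two oxygen-bearing carbons), while unit A is a non-phenolic aryl ether and far less reactive.

**Step 6**
Reactants: 1 umbelliferone
Product: 10 7-hydroxy-8-iodo-2H-chromen-2-one (8-iodoumbelliferone)
Conditions: I2 (1.0 equiv), KI, 25% aq. NH3, 0 °C to rt; then dil. HCl
Reagents that add atoms: iodine, II
Why: The same phenolate-directed electrophilic iodination, a standard preparation of the 8-iodide of umbelliferone.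

**Step 7**
Reactants: 10 8-iodoumbelliferone; 11 chloromethyl methyl sulfide
Product: 12 8-iodo-7-[(methylsulfanyl)methoxy]-2H-chromen-2-one (methylthiomethyl ether)
Conditions: NaH, DMF, 0 °C; then 11, NaI (cat.), rt
Reagents that add atoms: none
Why: Williamson-type O-alkylation of the sodium phenolate with the α-chloro sulfide gives a storable O,S-acetal that already carries the future bridge carbon.

**Step 8**
Reactants: 12 methylthiomethyl ether
Product: 13 7-(chloromethoxy)-8-iodo-2H-chromen-2-one (aryl chloromethyl ether)
Conditions: SO2Cl2 (1.0 equiv), CH2Cl2, 0 °C; volatiles removed in vacuo, used crude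
Reagents that add atoms: sulfuryl chloride, O=S(=O)(Cl)Cl
Why: Chlorinolysis of an O,S-acetal, the established route to aryl chloromethyl ethers, in which sulfur is chlorinated much faster than arene, alkene or iodide and the chlorosulfonium salt collapses with C–S cleavage and uptake of chloride.

**Step 9**
Reactants: 9 8-iodo A–B phenol; 13 aryl chloromethyl ether
Product: 14 formal-tethered bis(8-iodo) tricoumarin, 8-iodo-7-{[(8-iodo-2-oxo-2H-chromen-7-yl)oxy]methoxy}-3-[(2-oxo-2H-chromen-7-yl)oxy]-2H-chromen-2-one
Conditions: 9, NaH (1.0 equiv), DMF, 0 °C; then 13 in THF, 0 °C to rt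
Reagents that add atoms: none
Why: SN2 displacement (Williamson type) on the reactive α-chloro ether by the preformed, dry phenolate joins two different phenols through one carbon, and the stepwise order keeps symmetrical formals out.

**Step 10**
Reactants: 14 formal-tethered bis(8-iodo) tricoumarin
Product: 15 formal-bridged triumbelletin (O7,O7'-methylene; dibenzo[d,f][1,3]dioxepine core)
Conditions: Ni(cod)2 (2.5 equiv), 2,2'-bipyridine (2.5 equiv), DMF, 60 °C, slow addition of 14 (final ca. 3 mM), Ar
Reagents that add atoms: none
Why: Zerovalent nickel bound to bipyridine inserts into both C8–I bonds, aryl transfer between the two arylnickel iodide centres expels NiI2, and the resulting diaryl complex of divalent nickel, an eight-membered nickelacycle, reductively eliminates to form C8(B)–C8(C). The closest known reaction type is the nickel-mediated Ullmann-type (Yamamoto-type) reductive coupling of tethered aryl halides to bridged biaryls. The one ring closed is the seven-membered 1,3-dioxepine (C8–C7–O–CH2–O–C7'–C8'), formed by contraction of the nickelacycle through aryl–aryl bond formation between the two ends of the O–CH2–O tether. No stereocentre arises, and the twisted biaryl axis is produced as a racemate. The step needs cross- over homo-coupling and exclusive C8/C8' connectivity, which the bridge, the placement of iodine only at the two C8 positions and the high dilution secure. Chemoselectivity rests on C–I insertion being far faster at 60 °C than any reaction of the lactone acyl–O or aryl ether C–O bonds, and the excess of nickel offsets binding to the three C3=C4 alkenes.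

**Step 11**
Reactants: 15 formal-bridged triumbelletin
Product: 16 triumbelletin
Conditions: BCl3 (5 equiv), CH2Cl2, −78 to 0 °C; then H2O
Reagents that add atoms: none
Why: Lewis-acid acetal cleavage, as known for methylenedioxy arenes, in which BCl3 binds a formal oxygen and chloride opens the only sp3 C–O bonds present, water then freeing both phenols, while the aryl vinyl ether and the lactones offer no such bond.

**Compound list**
1 | umbelliferone (7-hydroxy-2H-chromen-2-one) | O=c1ccc2ccc(O)cc2o1 | starting material
2 | ethyl bromoacetate | CCOC(=O)CBr | starting material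
3 | ethyl 2-[(2-oxo-2H-chromen-7-yl)oxy]acetate | CCOC(=O)COc1ccc2ccc(=O)oc2c1 | intermediate
4 | 2-[(2-oxo-2H-chromen-7-yl)oxy]acetic acid | OC(=O)COc1ccc2ccc(=O)oc2c1 | intermediate
5 | 2,4-dihydroxybenzaldehyde | O=Cc1ccc(O)cc1O | starting material
6 | 5-acetoxy-2-formylphenyl 2-[(2-oxo-2H-chromen-7-yl)oxy]acetate (not isolated) | O=Cc1ccc(OC(C)=O)cc1OC(=O)COc1ccc2ccc(=O)oc2c1 | intermediate
7 | 2-oxo-3-[(2-oxo-2H-chromen-7-yl)oxy]-2H-chromen-7-yl acetate | O=c1ccc2ccc(Oc3cc4ccc(OC(C)=O)cc4oc3=O)cc2o1 | intermediate
8 | 7-hydroxy-3-[(2-oxo-2H-chromen-7-yl)oxy]-2H-chromen-2-one | O=c1ccc2ccc(Oc3cc4ccc(O)cc4oc3=O)cc2o1 | intermediate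
9 | 7-hydroxy-8-iodo-3-[(2-oxo-2H-chromen-7-yl)oxy]-2H-chromen-2-one | O=c1ccc2ccc(Oc3cc4ccc(O)c(I)c4oc3=O)cc2o1 | intermediate
10 | 7-hydroxy-8-iodo-2H-chromen-2-one | O=c1ccc2ccc(O)c(I)c2o1 | intermediate
11 | chloromethyl methyl sulfide | CSCCl | starting material
12 | 8-iodo-7-[(methylsulfanyl)methoxy]-2H-chromen-2-one | CSCOc1ccc2ccc(=O)oc2c1I | intermediate
13 | 7-(chloromethoxy)-8-iodo-2H-chromen-2-one | ClCOc1ccc2ccc(=O)oc2c1I | intermediate
14 | formal-tethered bis(8-iodo) tricoumarin | O=c1ccc2ccc(Oc3cc4ccc(OCOc5ccc6ccc(=O)oc6c5I)c(I)c4oc3=O)cc2o1 | intermediate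
15 | formal-bridged triumbelletin | O=c1ccc2ccc(Oc3cc4ccc5OCOc6ccc7ccc(=O)oc7c6-c5c4oc3=O)cc2o1 | intermediate
16 | triumbelletin | O=c1ccc2ccc(Oc3cc4ccc(O)c(-c5c(O)ccc6ccc(=O)oc56)c4oc3=O)cc2o1 | target

**Totals**
Total step count: 11.
Longest linear sequence: 8 (steps 1, 2, 3, 4, 5, 9, 10, 11).

**Steps most likely to fail**

Step 10.
- Risk: aryl transfer and reductive elimination at an axis with four ortho substituents may be slow. Protodeiodination and intermolecular oligomerisation could then compete, and nickel may be held back by the coumarin alkenes.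
- Fallback: replace the reductive coupling of two iodides by a palladium-catalysed intramolecular direct arylation that needs only one iodide.
- Route: it sets out from phenol 8 and chloromethyl ether 13. NaH in DMF, as in step 9, should give the mono-iodide formal 7-{[(8-iodo-2-oxo-2H-chromen-7-yl)oxy]methoxy}-3-[(2-oxo-2H-chromen-7-yl)oxy]-2H-chromen-2-one F1.
- Closure: Pd(OAc)2, PCy3·HBF4, PivOH and K2CO3 in DMA at 110 °C should then effect concerted metalation–deprotonation at C8–H of unit B. This is the most acidic C–H, lying between O7 and O1. The same seven-membered ring closes and the route is rejoined at 15.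

Step 9.
- Risk: the chloromethyl ether may hydrolyse or scramble before the hindered, weakly nucleophilic ortho-iodophenolate attacks.
- Fallback: give up the directed assembly for a one-pot statistical formal synthesis with a C1 dielectrophile.
- Route: it sets out from 9 and 10, with 10 in about fivefold excess. Bromochloromethane (ClCBr) and Cs2CO3 in DMF at 60 °C generate the chloromethyl ethers in the presence of both phenolates.
- Outcome: the valuable partner 9 should be channelled mainly into the mixed formal, rejoining the route at 14. The surplus of 10 ends as the symmetrical formal bis[(8-iodo-2-oxo-2H-chromen-7-yl)oxy]methane F2, which is removed by chromatography.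

Step 5.
- Risk: attack at C6, double iodination, or poor solubility of the large phenolate in aqueous ammonia may erode site control.
- Fallback: install the iodine before unit B exists, starting from 5.
- Route: I2/HIO3 in aqueous EtOH should give 2,4-dihydroxy-3-iodobenzaldehyde F3, which can be purified from isomers at the small-molecule stage. Perkin condensation with 4 under the conditions of step 3 should give 8-iodo-2-oxo-3-[(2-oxo-2H-chromen-7-yl)oxy]-2H-chromen-7-yl acetate F4. Acid methanolysis as in step 4 rejoins the route at 9.

**Further compounds**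
F1 | step 10 | 7-{[(8-iodo-2-oxo-2H-chromen-7-yl)oxy]methoxy}-3-[(2-oxo-2H-chromen-7-yl)oxy]-2H-chromen-2-one | O=c1ccc2ccc(Oc3cc4ccc(OCOc5ccc6ccc(=O)oc6c5I)cc4oc3=O)cc2o1
F2 | step 9 | bis[(8-iodo-2-oxo-2H-chromen-7-yl)oxy]methane | O=c1ccc2ccc(OCOc3ccc4ccc(=O)oc4c3I)c(I)c2o1
F3 | step 5 | 2,4-dihydroxy-3-iodobenzaldehyde | O=Cc1ccc(O)c(I)c1O
F4 | step 5 | 8-iodo-2-oxo-3-[(2-oxo-2H-chromen-7-yl)oxy]-2H-chromen-7-yl acetate | O=c1ccc2ccc(Oc3cc4ccc(OC(C)=O)c(I)c4oc3=O)cc2o1
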